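**Retrosynthetic overview** (chromene numbering for the target)

- Target ⇒ open-chain δ-hydroxy-β-diketo ester + 5-methylhex-4-enoyl chloride. C-acylation makes C4a–C5, a Dieckmann closure C6–C7 forms ring A, then acid cyclodehydration O1–C8a forms ring B, all in the last flask (ring A first, ring B second).
- Hydroxy diketo ester ⇒ quaternary methyl ketone ester + Weinreb amide of (S)-3-hydroxybutanoate (bond C4–C4a). C2 comes unchanged from the chiral pool.
- Quaternary C8 ⇒ ethyl (S)-3-hydroxybutanoate by two Fráter–Seebach alkylations (geranyl bromide, then MeI), then oxidation of the directing carbinol, which becomes C8a.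

Assumption: enolised polycarbonyl compounds are written as one tautomer each, and 5-methylhex-4-enoic acid is bought as a catalogue compound.

**Route**

Step 1
Reactants: 1 ethyl (3S)-3-hydroxybutanoate; 2 geranyl bromide, (2E)-1-bromo-3,7-dimethylocta-2,6-diene
Product: 3 ethyl (2S,3S)-2-[(2E)-3,7-dimethylocta-2,6-dien-1-yl]-3-hydroxybutanoate
Conditions: LiN(i-Pr)2 (2.2 equiv), THF, −50 to −20 °C; then 2, DMPU, −78 to 0 °C
Reagents that add atoms: none
Why: Fráter–Seebach alkylation, in which the lithium-chelated alkoxide/enolate dianion takes up the allylic bromide on the face anti to the C3 methyl group and so sets C2 as (S) (anti product, about 95:5).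

Step 2
Reactants: 3 ethyl (2S,3S)-2-[(2E)-3,7-dimethylocta-2,6-dien-1-yl]-3-hydroxybutanoate
Product: 4 ethyl (2R,3S)-2-[(2E)-3,7-dimethylocta-2,6-dien-1-yl]-3-hydroxy-2-methylbutanoate
Conditions: LiN(i-Pr)2 (2.4 equiv), THF–DMPU, −78 to −15 °C; then MeI, −78 to 0 °C
Reagents that add atoms: iodomethane, CI
Why: Second Fráter–Seebach alkylation, in which the chelated tetrasubstituted enolate is again attacked anti to the C3 methyl group, so MeI sets the quaternary carbon (later C8) as (R).

Step 3
Reactants: 4 ethyl (2R,3S)-2-[(2E)-3,7-dimethylocta-2,6-dien-1-yl]-3-hydroxy-2-methylbutanoate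
Product: 5 ethyl (2R,4E)-2-acetyl-2,5,9-trimethyldeca-4,8-dienoate
Conditions: Dess–Martin periodinane, CH2Cl2, 0 to 23 °C
Reagents that add atoms: none
Why: Dess–Martin oxidation turns the directing carbinol into the methyl ketone (later C8a with C4a); the α-carbon is quaternary and cannot epimerise, and the trisubstituted alkenes are untouched.

Step 4
Reactants: 1 ethyl (3S)-3-hydroxybutanoate
Product: 6 (3S)-3-hydroxy-N-methoxy-N-methylbutanamide
Conditions: MeNH(OMe)·HCl, i-PrMgCl (4 equiv), THF, −20 to 0 °C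
Reagents that add atoms: N,O-dimethylhydroxylamine hydrochloride, CNOC.Cl
Why: Weinreb amide formation by the magnesium amide of N,O-dimethylhydroxylamine; the carbinol sits as its magnesium alkoxide and keeps the (S) configuration.

Step 5
Reactants: 5 ethyl (2R,4E)-2-acetyl-2,5,9-trimethyldeca-4,8-dienoate; 6 (3S)-3-hydroxy-N-methoxy-N-methylbutanamide
Product: 7 ethyl (2R,7S)-2-[(2E)-3,7-dimethylocta-2,6-dien-1-yl]-7-hydroxy-2-methyl-3,5-dioxooctanoate
Conditions: LiN(i-Pr)2 (2.1 equiv), THF, −78 °C; then 6, −78 to 0 °C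
Reagents that add atoms: none
Why: Claisen-type acylation of the kinetic lithium enolate (the acetyl methyl is the only enolisable position of 5) by the Weinreb amide, whose chelated tetrahedral adduct stops at the ketone stage; this joins C4 to C4a and carries the (S)-carbinol in unchanged.

Step 6
Reactants: 8 5-methylhex-4-enoic acid
Product: 9 5-methylhex-4-enoyl chloride
Conditions: (COCl)2, DMF (cat.), CH2Cl2, 0 to 23 °C
Reagents that add atoms: oxalyl chloride, O=C(Cl)C(Cl)=O
Why: Acid chloride formation through the Vilsmeier-type chloroiminium catalyst; no stereocenter is involved and the trisubstituted alkene is inert under these conditions.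

Step 7
Reactants: 7 ethyl (2R,7S)-2-[(2E)-3,7-dimethylocta-2,6-dien-1-yl]-7-hydroxy-2-methyl-3,5-dioxooctanoate; 9 5-methylhex-4-enoyl chloride
Product: 12 (2S,8R)-8-[(2E)-3,7-dimethylocta-2,6-dien-1-yl]-5-hydroxy-2,8-dimethyl-6-(3-methylbut-2-en-1-yl)-2,3-dihydro-4H-chromene-4,7(8H)-dione, via acyclic triketone 10 (not isolated), via acyl trione 11 (not isolated)
Conditions: MgBr2·OEt2, i-Pr2NEt, THF, 0 °C, then 9; then LiN(i-Pr)2 (5 equiv), −78 to −20 °C; then 2 M HCl, 23 °C
Reagents that add atoms: none
Why: Proposed new method: soft enolisation C-acylates only the magnesium diketonate of 7 to give 10 (Rathke/Coltart-type acylation), LiN(i-Pr)2 then removes a C6 proton and the carbanion closes ring A on the hindered ester (Dieckmann, as in syncarpic acid syntheses) to give 11, and acid closes ring B by cyclodehydration of the side-chain hydroxyl onto the C8a ketone, which is the free ketone of the 3,5-dihydroxy-2-acyl-dienone tautomer (as in lupulone) while C5–OH stays hydrogen-bonded to the acyl carbonyl; the closest known reactions are acylation/Dieckmann routes to acylphloroglucinol-type triones and the acid cyclisation of δ-hydroxy-β-diketones to 2,3-dihydro-4H-pyran-4-ones, and C2 and C8 are carried through because no bond at either centre is broken.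

**Compound list**

1 | ethyl (3S)-3-hydroxybutanoate | C[C@H](O)CC(=O)OCC | starting material
2 | geranyl bromide, (2E)-1-bromo-3,7-dimethylocta-2,6-diene | CC(C)=CCC/C(C)=C/CBr | starting material
3 | ethyl (2S,3S)-2-[(2E)-3,7-dimethylocta-2,6-dien-1-yl]-3-hydroxybutanoate | CC(C)=CCC/C(C)=C/C[C@@H]([C@H](C)O)C(=O)OCC | intermediate
4 | ethyl (2R,3S)-2-[(2E)-3,7-dimethylocta-2,6-dien-1-yl]-3-hydroxy-2-methylbutanoate | CC(C)=CCC/C(C)=C/C[C@](C)([C@H](C)O)C(=O)OCC | intermediate
5 | ethyl (2R,4E)-2-acetyl-2,5,9-trimethyldeca-4,8-dienoate | CC(C)=CCC/C(C)=C/C[C@](C)(C(C)=O)C(=O)OCC | intermediate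
6 | (3S)-3-hydroxy-N-methoxy-N-methylbutanamide | C[C@H](O)CC(=O)N(C)OC | intermediate
7 | ethyl (2R,7S)-2-[(2E)-3,7-dimethylocta-2,6-dien-1-yl]-7-hydroxy-2-methyl-3,5-dioxooctanoate | CC(C)=CCC/C(C)=C/C[C@](C)(C(=O)CC(=O)C[C@H](C)O)C(=O)OCC | intermediate
8 | 5-methylhex-4-enoic acid | CC(C)=CCCC(=O)O | starting material
9 | 5-methylhex-4-enoyl chloride | CC(C)=CCCC(=O)Cl | intermediate
10 | ethyl (2R)-2-[(2E)-3,7-dimethylocta-2,6-dien-1-yl]-4-[(3S)-3-hydroxybutanoyl]-2,9-dimethyl-3,5-dioxodec-8-enoate (acyclic triketone, not isolated) | CC(C)=CCC/C(C)=C/C[C@](C)(C(=O)C(C(=O)C[C@H](C)O)C(=O)CCC=C(C)C)C(=O)OCC | intermediate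
11 | (6S)-6-[(2E)-3,7-dimethylocta-2,6-dien-1-yl]-3,5-dihydroxy-2-[(3S)-3-hydroxybutanoyl]-6-methyl-4-(3-methylbut-2-en-1-yl)cyclohexa-2,4-dien-1-one (acyl trione, not isolated) | O=C1C(C(=O)C[C@H](C)O)=C(O)C(CC=C(C)C)=C(O)[C@]1(C)C/C=C(\C)CCC=C(C)C | intermediate
12 | (2S,8R)-8-[(2E)-3,7-dimethylocta-2,6-dien-1-yl]-5-hydroxy-2,8-dimethyl-6-(3-methylbut-2-en-1-yl)-2,3-dihydro-4H-chromene-4,7(8H)-dione | CC(C)=CCC/C(C)=C/C[C@@]1(C)C(=O)C(CC=C(C)C)=C(O)C2=C1O[C@@H](C)CC2=O | target

**Totals**

Total step count: 7. Longest linear sequence: 5 steps (1 → 3 → 4 → 5 → 7 → 12; steps 1, 2, 3, 5 and 7).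

**Three steps most likely to fail, each with a fallback**

Step 7 is the most exposed. Three things can go wrong:
- after LiN(i-Pr)2 is added, the pendant lithium alkoxide can take an acyl group back from C4a (retro-Claisen);
- C3 can be deprotonated instead of C6;
- the cyclodehydration can close on C5 instead of C8a.

The regiochemistry of ring B rests on the tautomer argument in step 7 and must be checked on the product (HMBC from H-2 to C8a). Fallback: set out from 7 and make the rings in separate, isolated stages with the hydroxyl masked. Et3SiCl and imidazole give the triethylsilyl ether of 7 F1. The same MgBr2·OEt2/i-Pr2NEt acylation with 9 gives the silyl-protected acyclic triketone F2, which can be isolated because no free hydroxyl is left to shift an acyl group or to cyclise early. LiN(i-Pr)2 closes ring A to the silyl-protected acyl trione F3. HF·pyridine then removes the silyl group and closes ring B, which returns to 12.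

Step 2 builds a quaternary carbon on a hindered dianion and can stall or lose selectivity. Fallback: set out from 3 and do the methylation on a rigid four-membered ring. LiOH gives the hydroxy acid F4. PhSO2Cl in pyridine closes it with retention to the trans β-lactone F5. LiN(i-Pr)2 and MeI at −78 °C methylate the lactone enolate anti to the C4 methyl group to give the α-methyl β-lactone F6. NaOEt in EtOH opens the lactone at the acyl carbon and returns to 4.

Step 5 can give low conversion (enolate quenched by the amide hydroxyl), and 7 can cyclise to the dihydropyranone on acidic work-up or silica. Fallback: set out from 5 and change the acyl donor from an amide to a strained lactone. The lithium enolate of 5 is treated with bought (4S)-4-methyloxetan-2-one, which opens at the acyl carbon and gives the lithium alkoxide of 7 directly, with no leaving group and no tetrahedral adduct to break down on work-up. This returns to 7 and makes no new compound, entry F0.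

**Further compounds**

F1 | step 7 | ethyl (2R,7S)-2-[(2E)-3,7-dimethylocta-2,6-dien-1-yl]-2-methyl-3,5-dioxo-7-[(triethylsilyl)oxy]octanoate | CC(C)=CCC/C(C)=C/C[C@](C)(C(=O)CC(=O)C[C@H](C)O[Si](CC)(CC)CC)C(=O)OCC
F2 | step 7 | ethyl (2R)-2-[(2E)-3,7-dimethylocta-2,6-dien-1-yl]-2,9-dimethyl-3,5-dioxo-4-{(3S)-3-[(triethylsilyl)oxy]butanoyl}dec-8-enoate | CC(C)=CCC/C(C)=C/C[C@](C)(C(=O)C(C(=O)C[C@H](C)O[Si](CC)(CC)CC)C(=O)CCC=C(C)C)C(=O)OCC
F3 | step 7 | (6S)-6-[(2E)-3,7-dimethylocta-2,6-dien-1-yl]-3,5-dihydroxy-6-methyl-4-(3-methylbut-2-en-1-yl)-2-{(3S)-3-[(triethylsilyl)oxy]butanoyl}cyclohexa-2,4-dien-1-one | O=C1C(C(=O)C[C@H](C)O[Si](CC)(CC)CC)=C(O)C(CC=C(C)C)=C(O)[C@]1(C)C/C=C(\C)CCC=C(C)C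
F4 | step 2 | (2S,3S)-2-[(2E)-3,7-dimethylocta-2,6-dien-1-yl]-3-hydroxybutanoic acid | CC(C)=CCC/C(C)=C/C[C@@H]([C@H](C)O)C(=O)O
F5 | step 2 | (3S,4S)-3-[(2E)-3,7-dimethylocta-2,6-dien-1-yl]-4-methyloxetan-2-one | CC(C)=CCC/C(C)=C/C[C@H]1[C@H](C)OC1=O
F6 | step 2 | (3R,4S)-3-[(2E)-3,7-dimethylocta-2,6-dien-1-yl]-3,4-dimethyloxetan-2-one | CC(C)=CCC/C(C)=C/C[C@]1(C)[C@H](C)OC1=O
F0 | step 5 | none | none
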